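## Structural features

The target is a flat, achiral pentacycle: a coumestan (benzene ring A, pyranone ring B, furan ring C, benzene ring D) with a 2,2-dimethyl-3,4-dihydro-2H-pyran (ring E) fused to ring A, its oxygen on C1 and its benzylic CH2 on C2. Ring A is a fully differentiated phloroglucinol: ring E oxygen at C1, methoxy at C3, lactone oxygen O5 at C4a, carbon substituents at C2 and C11b, and one C–H at C4. Ring D carries a single free phenol at C9, para to C6b and meta to the furan oxygen O11. There is no stereocentre, so no stereocentres stand next to each other and the whole problem is regiochemical. The fragile sites are the lactone (hydroxide, organometallics), the electron-rich C4–H (electrophiles, oxidants), the free phenol and, under strong acid, the tertiary ether of ring E. The real difficulties are two: ring E must be oriented with its oxygen on C1 and not on C3, and a benzofuran with exactly one oxygen, at C9, must be annulated onto the C6a=C11a bond of the pyranone. The key step uses the fact that C6a and the oxygen on C11a can each carry one alkyne arm, so that the six carbons of ring D arise from three two-carbon units. A (2+2+2) cycloaddition then forms C6b–C10a, C10–C9 and C8–C7 and closes rings C and D at once, with boron marking C9 for the hydroxyl.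

## Logic of the disconnections

19 to 18: the C7–H bond is traced back to a C7–Si bond. The silyl group is the steering element of the cycloaddition and is therefore removed last. This costs one step but buys the regiocontrol. The forward step must protonate C7 ipso without harming the lactone or ring E.

18 to 17: the C9–O bond is traced back to a C9–B bond. Boron can be placed at a defined carbon during ring construction and converted to OH afterwards, so ring D needs no phenol protecting group. The oxidation must spare the lactone and the C–Si bond.

17 to 15 and 16: C6b–C10a, C10–C9 and C8–C7 are cut, which removes rings C and D together. The pentacycle falls to a tricyclic coumarin diyne and a two-carbon boryl unit, the largest simplification in the plan. The forward step must orient 16 so that boron ends at C9, and must be faster than self-trimerisation of 16 and decay of the ynol ether. 15 keeps silicon on the C7 terminus and hydrogen on the C10 terminus, because that combination is what the orientation requires.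

15 to 12 (through 13 and 14): the O–C≡C–H unit is traced back to an O-(1,2-dichlorovinyl) group. A terminal ynol ether on an acyl-like oxygen would not survive palladium, copper and amine, so it is unmasked last and used at once. The forward step needs a base that eliminates and dechlorinates without adding to the lactone.

12 to 10 and 11: the C6a–C6b bond (ring carbon to alkyne) is cut, as an sp2–sp coupling. This removes the silylalkyne arm. The coupling must take the C–I bond and leave the vinylic C–Cl bonds.

10 to 7 and 8: the O11–C10a bond is cut, so that the two-carbon unit on oxygen comes from a C2 chloroalkene. The ambident coumarin oxyanion must react at oxygen, which is why 7 already carries iodine on the competing carbon.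

7 to 6: the C–I bond is cut. The forward iodination must choose the enolic carbon over the C–H of ring A.

6 to 5: O5–C6 and C6–C6a are cut, which opens ring B to an ortho-hydroxyacetophenone and a one-carbon carbonyl donor. The forward condensation needs a free phenol next to the acetyl group.

5 to 2 and 3: ring E is cut at its aryl–CH2 bond and its O–CMe2 bond, giving a dihydroxy-methoxyacetophenone and a C5 allylic alcohol. The prenyl unit must cyclise onto the hydroxyl that becomes the C1 oxygen. This is guaranteed because its other neighbour in 2 is already a methyl ether.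

2 to 1: the O–CH3 bond is cut. The forward methylation must select the one hydroxyl that is not hydrogen-bonded to the ketone.

## Other disconnections considered

Alternative 1: The cut runs through ring A (C4–C4a, C3–C4, C1–C2, C1–C11b). It leaves a benzofuran-fused pyranone with a diazoacetyl group on the carbon next to the ring oxygen, the diazoketone A1, and the ynol ether A3 (1-methoxy-5-methylhex-4-en-1-yne).

- Forward step: irradiation of A1 would cause Wolff rearrangement to the vinylketene A2, whose alkene is the pyranone C4a=C11b bond. Cycloaddition of A3, four-electron ring opening and 6π closure (Danheiser benzannulation) would give the phenol A4, 9-benzyloxy-1-hydroxy-3-methoxy-2-prenylcoumestan. Acid-mediated closure of ring E and debenzylation would finish.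
- In favour: the contiguous hydroxyl/prenyl/methoxy pattern is set in one operation by the polarity of the ynol ether. The prenyl group of A4 has only one phenolic neighbour, so ring E can only close onto the C1 oxygen. Ring D brings its oxygen from the start, so no steering group has to be removed.
- Against: A1 requires rings B, C and D to be built first as a pyranone acid derivative, a synthesis in itself. The ketene alkene belongs to an electron-poor pyranone, a partner with little analogy. The extended chromophore competes for the light. A3 is non-commercial and acid-sensitive, and its alkene could intercept the ketene.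
- Comparison: on the ring A pattern this alternative is the better of the two, because the regiochemistry is inherent. The chosen plan settles ring A by phloroglucinol chemistry and spends its key step on rings C and D. Both key steps are multi-bond cascades without close analogy on these ring systems, so they are about equal in risk; the benzannulation closes one ring, the cyclotrimerisation two. Both need two steps after the key step. Before it, A1 and A3 together would need clearly more steps than the seven leading to 15, although the convergence of Alternative 1 is equal or better.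

Alternative 2: The cut removes the two bonds joining the halves of ring B, O5–C4a and C11a–C11b. The fragments are the silyl triflate A5 and 6-(benzyloxy)-2-bromobenzofuran-3-carboxylic acid A7.

- Forward step: CsF would release the aryne A6 from A5. The carboxylate of A7 would add through oxygen to the aryne carbon remote from the ring E oxygen. The aryl anion, now next to that oxygen, would displace bromide at C2 of the benzofuran and give the 9-O-benzyl ether of the target A8. One hydrogenolysis would follow.
- In favour: it is the most convergent plan, with one step after the key step. The ring E oxygen polarises the aryne in the required sense. The ring D oxygen is fixed by choosing a 6-oxygenated benzofuran, which is better than a steering group.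
- Against: A5 is a hexasubstituted benzene with adjacent silyl and triflate groups, and its regiodefined synthesis would be long. Carboxylates are weak aryne nucleophiles, and protonation of the aryl anion before ring closure would stop the sequence at the open ester.
- Comparison: this plan addresses only the ring B junction and moves the ring A and ring D patterns into fragment synthesis. Its polar, stepwise mechanism has closer analogy (aryne insertion with trapping by an ortho electrophile) than the cyclotrimerisation, so on precedent it is equal or better. Its longest linear sequence would probably be shorter, but the total count higher because A5 and A7 must both be made.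

Alternative 3: The cut is the C2–C(benzylic) bond of ring E, starting from a coumestan that carries a 1,1-dimethylpropargyl ether on the C1 oxygen, A9.

- Forward step: heating A9 would cause a [3,3] shift to C2, enolisation, a 1,5-hydrogen shift and oxa-6π closure to the chromene A10. A single hydrogenation would then saturate the chromene and remove the benzyl group.
- In favour: the cascade is thermal, reagent-free and very well precedented. C2 is the only free ortho position, so the regiochemistry is unambiguous. The final hydrogenation does two jobs.
- Against: it makes ring E only. The complete coumestan, with the C1 oxygen free, the C3 oxygen methylated and the C9 oxygen protected, must first be made by some other ring C/D construction. Etherification of the hindered C1 phenol with a tertiary propargylic halide is capricious.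
- Comparison: on the orientation of ring E it is the equal of the chosen plan, since in both only one site can react. On mechanistic certainty it is the better. It contributes nothing to rings C and D, so the overall sequence would be longer and would need protecting groups that the chosen plan avoids.

Key step: step 8

Remark (assumption on the chemistry): 15 is assumed too labile to store and is carried into step 8 at once. The pentacycle is numbered as a coumestan, and "ring-E-fused" means the 2,2-dimethyl-3,4-dihydro-2H-pyran fused with its oxygen on C1 and its CH2 on C2.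

## Route

Step 1
Reactants: 1 2,4,6-trihydroxyacetophenone
Product: 2 2,6-dihydroxy-4-methoxyacetophenone
Conditions: Me2SO4 (1.0 equiv), K2CO3 (1.1 equiv), acetone, reflux
Reagents that add atoms: dimethyl sulfate, COS(=O)(=O)OC
Why: Williamson-type O-methylation; the two hydroxyls flanking the acetyl group are hydrogen-bonded to the carbonyl and less nucleophilic, so one equivalent should methylate the para hydroxyl. This fixes the C3 methoxy group before ring E is made.

Step 2
Reactants: 2 2,6-dihydroxy-4-methoxyacetophenone; 3 2-methylbut-3-en-2-ol
Product: 5 1-(7-hydroxy-5-methoxy-2,2-dimethylchroman-8-yl)ethan-1-one, via C-prenyl phenol 4 (not isolated)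
Conditions: 3 (1.1 equiv), BF3·OEt2, dioxane, rt; then TsOH·H2O (cat.), toluene, 80 °C
Reagents that add atoms: none
Why: Friedel–Crafts prenylation by the dimethylallyl cation at the ring carbon between OH and OMe (the two free positions are equivalent), then acid-catalysed Markovnikov hydroalkoxylation closes ring E. Only the hydroxyl next to the acetyl group flanks the prenyl chain, its other neighbour being the methyl ether, so the ring E oxygen must end at the future C1.

Step 3
Reactants: 5 1-(7-hydroxy-5-methoxy-2,2-dimethylchroman-8-yl)ethan-1-one
Product: 6 10-hydroxy-5-methoxy-2,2-dimethyl-3,4-dihydro-2H,8H-pyrano[2,3-f]chromen-8-one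
Conditions: NaH (4 equiv), (EtO)2CO, toluene, 110 °C; then aq. HCl
Reagents that add atoms: diethyl carbonate, CCOC(=O)OCC
Why: Standard 4-hydroxycoumarin synthesis: Claisen-type acylation of the ketone enolate by the carbonate and lactonisation onto the ortho phenoxide build ring B. The chroman and the methyl ether are inert to NaH.

Step 4
Reactants: 6 10-hydroxy-5-methoxy-2,2-dimethyl-3,4-dihydro-2H,8H-pyrano[2,3-f]chromen-8-one
Product: 7 10-hydroxy-9-iodo-5-methoxy-2,2-dimethyl-3,4-dihydro-2H,8H-pyrano[2,3-f]chromen-8-one
Conditions: I2 (1.05 equiv), Na2CO3, THF/H2O, 0 °C to rt; then aq. HCl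
Reagents that add atoms: iodine, II
Why: Electrophilic iodination of the vinylogous carboxylate at its central carbon, which is far more nucleophilic than the lone C–H of ring A. The iodine blocks C-attack in step 5 and is the handle for step 6.

Step 5
Reactants: 7 10-hydroxy-9-iodo-5-methoxy-2,2-dimethyl-3,4-dihydro-2H,8H-pyrano[2,3-f]chromen-8-one; 8 trichloroethylene
Product: 10 10-{[(E)-1,2-dichloroethenyl]oxy}-9-iodo-5-methoxy-2,2-dimethyl-3,4-dihydro-2H,8H-pyrano[2,3-f]chromen-8-one, via dichloroacetylene 9 (not isolated)
Conditions: 8 (2 equiv), K2CO3 (2 equiv), DMF, 60 °C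
Reagents that add atoms: none
Why: Carbonate dehydrochlorinates 8 to 9 and the coumarin oxyanion adds across it in anti fashion to give the (E)-dichlorovinyl ether, the way phenols are converted into aryl dichlorovinyl ethers. With the central carbon iodinated, the ambident anion should react at oxygen.

Step 6
Reactants: 10 10-{[(E)-1,2-dichloroethenyl]oxy}-9-iodo-5-methoxy-2,2-dimethyl-3,4-dihydro-2H,8H-pyrano[2,3-f]chromen-8-one; 11 trimethylsilylacetylene
Product: 12 10-{[(E)-1,2-dichloroethenyl]oxy}-5-methoxy-2,2-dimethyl-9-[(trimethylsilyl)ethynyl]-3,4-dihydro-2H,8H-pyrano[2,3-f]chromen-8-one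
Conditions: 11 (1.5 equiv), PdCl2(PPh3)2 (3 mol %), CuI (5 mol %), Et3N (3 equiv), THF, rt
Reagents that add atoms: none
Why: Sonogashira coupling; zerovalent palladium should insert into the C–I bond of the iodo-enone much faster than into the vinylic C–Cl bonds at room temperature. It is run before the ynol ether exists, so that 11 is the only terminal alkyne present.

Step 7
Reactants: 12 10-{[(E)-1,2-dichloroethenyl]oxy}-5-methoxy-2,2-dimethyl-9-[(trimethylsilyl)ethynyl]-3,4-dihydro-2H,8H-pyrano[2,3-f]chromen-8-one
Product: 15 10-(ethynyloxy)-5-methoxy-2,2-dimethyl-9-[(trimethylsilyl)ethynyl]-3,4-dihydro-2H,8H-pyrano[2,3-f]chromen-8-one, via chloroethynyl ether 13 (not isolated), via lithium acetylide 14 (not isolated)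
Conditions: mesityllithium (2.2 equiv, preformed solution), THF, −78 °C; AcOH (2.5 equiv), −78 °C to rt; short filtration through basic alumina, used at once
Reagents that add atoms: none
Why: Base-induced conversion of a 1,2-dichlorovinyl ether into an alkynyl ether: vinylic deprotonation and loss of LiCl give 13, chlorine–lithium exchange at the sp carbon gives 14, and protonation gives 15. Mesityllithium is chosen because it is basic and halophilic but too hindered to add to the lactone carbonyl; the silylalkyne is untouched at −78 °C.

Step 8
Reactants: 15 10-(ethynyloxy)-5-methoxy-2,2-dimethyl-9-[(trimethylsilyl)ethynyl]-3,4-dihydro-2H,8H-pyrano[2,3-f]chromen-8-one; 16 ethynylboronic acid pinacol ester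
Product: 17 ring-E-fused 3-methoxy-9-(4,4,5,5-tetramethyl-1,3,2-dioxaborolan-2-yl)-7-(trimethylsilyl)coumestan
Conditions: [Rh(cod)2]BF4 (5 mol %), rac-BINAP (5 mol %), H2 pre-activation then Ar, 16 (3 equiv), slow addition of 15, (CH2Cl)2, rt to 50 °C
Reagents that add atoms: none
Why: Proposed new method: a cationic monovalent rhodium–bisphosphine centre should bind both alkynes of 15 and couple them oxidatively to a rhodacyclopentadiene (trivalent rhodium), which forms C6b–C10a and closes furan ring C as the five-membered ring spanned by the tether C6a–C11a–O11. Coordination and insertion of 16 into the Rh–C10 bond, followed by reductive elimination, should then form C10–C9 and C8–C7 and close benzene ring D; aromatisation makes this formal (2+2+2) cycloaddition irreversible. The closest known reaction types are the rhodium-catalysed cycloaddition of 2-alkynylaryl alkynyl ethers with monoalkynes to dibenzofurans and metal-catalysed cyclotrimerisations of diynes with alkynylboronates; new are the coumarin C=C bond in the tether, the ynol ether on an acyl-like oxygen and the boryl partner in this setting. No stereocentre is created. The selectivity that matters is the orientation of 16: the trimethylsilyl group shields the C7 end of the metallacycle, so the boryl-bearing carbon should bond to the unsubstituted C10 and the CH carbon to C7, which puts boron on C9 and avoids a vicinal SiMe3/boryl pair. Chemoselectivity against self-trimerisation of 16 and dimerisation of 15 is sought by an excess of 16 and slow addition of 15, and the silyl cap itself disfavours homo-coupling of 15. The lactone, the ethers and the C–B bond are spectators under these neutral conditions.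

Step 9
Reactants: 17 ring-E-fused 3-methoxy-9-(4,4,5,5-tetramethyl-1,3,2-dioxaborolan-2-yl)-7-(trimethylsilyl)coumestan
Product: 18 ring-E-fused 9-hydroxy-3-methoxy-7-(trimethylsilyl)coumestan
Conditions: NaBO3·4H2O (3 equiv), THF/H2O 1:1, rt; then aq. HCl
Reagents that add atoms: sodium perborate tetrahydrate, [Na+].[O-]OB=O.O.O.O.O
Why: Oxidation of an arylboronic ester: the peroxide adds to boron, the aryl group migrates to oxygen with retention of position, and hydrolysis releases the C9 phenol. Perborate is mild enough for the Ar–Si bond, and a lactone opened at this pH recloses on acidification.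

Step 10
Reactants: 18 ring-E-fused 9-hydroxy-3-methoxy-7-(trimethylsilyl)coumestan
Product: 19 ring-E-fused 9-hydroxy-3-methoxycoumestan (target CNP0304440.0)
Conditions: CF3CO2H/CH2Cl2 1:1, rt to 40 °C
Reagents that add atoms: none
Why: Electrophilic ipso-protodesilylation: protonation at C7 gives an arenium ion stabilised by the β-silicon and, through C6b, by the furan enol ether, and loss of the silyl group restores the arene. Relief of the compression between SiMe3 and the C6 carbonyl oxygen should help; the lactone, the aryl ethers and ring E tolerate CF3CO2H at this temperature.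

## Compound list

1 | 2,4,6-trihydroxyacetophenone | CC(=O)c1c(O)cc(O)cc1O | starting material
2 | 2,6-dihydroxy-4-methoxyacetophenone | CC(=O)c1c(O)cc(OC)cc1O | intermediate
3 | 2-methylbut-3-en-2-ol | CC(C)(O)C=C | starting material
4 | C-prenyl phenol, 1-[2,6-dihydroxy-4-methoxy-3-(3-methylbut-2-en-1-yl)phenyl]ethan-1-one (formed and consumed in step 2) | CC(=O)c1c(O)cc(OC)c(CC=C(C)C)c1O | intermediate
5 | 1-(7-hydroxy-5-methoxy-2,2-dimethylchroman-8-yl)ethan-1-one | CC(=O)c1c(O)cc(OC)c2c1OC(C)(C)CC2 | intermediate
6 | 10-hydroxy-5-methoxy-2,2-dimethyl-3,4-dihydro-2H,8H-pyrano[2,3-f]chromen-8-one (4-hydroxycoumarin carrying rings A and E) | COc1cc2oc(=O)cc(O)c2c2c1CCC(C)(C)O2 | intermediate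
7 | 10-hydroxy-9-iodo-5-methoxy-2,2-dimethyl-3,4-dihydro-2H,8H-pyrano[2,3-f]chromen-8-one | COc1cc2oc(=O)c(I)c(O)c2c2c1CCC(C)(C)O2 | intermediate
8 | trichloroethylene | ClC=C(Cl)Cl | starting material
9 | dichloroacetylene (formed and consumed in step 5) | ClC#CCl | intermediate
10 | 10-{[(E)-1,2-dichloroethenyl]oxy}-9-iodo-5-methoxy-2,2-dimethyl-3,4-dihydro-2H,8H-pyrano[2,3-f]chromen-8-one | COc1cc2oc(=O)c(I)c(O/C(Cl)=C\Cl)c2c2c1CCC(C)(C)O2 | intermediate
11 | trimethylsilylacetylene | C#C[Si](C)(C)C | starting material
12 | 10-{[(E)-1,2-dichloroethenyl]oxy}-5-methoxy-2,2-dimethyl-9-[(trimethylsilyl)ethynyl]-3,4-dihydro-2H,8H-pyrano[2,3-f]chromen-8-one | COc1cc2oc(=O)c(C#C[Si](C)(C)C)c(O/C(Cl)=C\Cl)c2c2c1CCC(C)(C)O2 | intermediate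
13 | chloroethynyl ether, 10-[(chloroethynyl)oxy]-5-methoxy-2,2-dimethyl-9-[(trimethylsilyl)ethynyl]-3,4-dihydro-2H,8H-pyrano[2,3-f]chromen-8-one (formed and consumed in step 7) | COc1cc2oc(=O)c(C#C[Si](C)(C)C)c(OC#CCl)c2c2c1CCC(C)(C)O2 | intermediate
14 | lithium acetylide of 15 (formed and consumed in step 7) | COc1cc2oc(=O)c(C#C[Si](C)(C)C)c(OC#C[Li])c2c2c1CCC(C)(C)O2 | intermediate
15 | 10-(ethynyloxy)-5-methoxy-2,2-dimethyl-9-[(trimethylsilyl)ethynyl]-3,4-dihydro-2H,8H-pyrano[2,3-f]chromen-8-one (4-ethynyloxy-3-silylethynyl coumarin carrying rings A and E) | COc1cc2oc(=O)c(C#C[Si](C)(C)C)c(OC#C)c2c2c1CCC(C)(C)O2 | intermediate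
16 | ethynylboronic acid pinacol ester (2-ethynyl-4,4,5,5-tetramethyl-1,3,2-dioxaborolane) | C#CB1OC(C)(C)C(C)(C)O1 | starting material
17 | ring-E-fused 3-methoxy-9-(4,4,5,5-tetramethyl-1,3,2-dioxaborolan-2-yl)-7-(trimethylsilyl)coumestan | COc1cc2oc(=O)c3c4c([Si](C)(C)C)cc(B5OC(C)(C)C(C)(C)O5)cc4oc3c2c2c1CCC(C)(C)O2 | intermediate
18 | ring-E-fused 9-hydroxy-3-methoxy-7-(trimethylsilyl)coumestan | COc1cc2oc(=O)c3c4c([Si](C)(C)C)cc(O)cc4oc3c2c2c1CCC(C)(C)O2 | intermediate
19 | ring-E-fused 9-hydroxy-3-methoxycoumestan, CNP0304440.0 | COc1cc2oc(=O)c3c4ccc(O)cc4oc3c2c2c1CCC(C)(C)O2 | target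

## Step count and least certain steps

Total step count: 10. Longest linear sequence: 10 steps (1 to 19); 3, 8, 11 and 16 are purchased.

**Step 8 (key step).** The most likely failure is that 16 trimerises with itself, or 15 oligomerises, faster than the cross-cycloaddition, because the silyl-capped alkyne conjugated to the lactone is a reluctant partner in the oxidative coupling. Metal-assisted hydration or cleavage of the acyl-like ynol ether, and erosion of the orientation of 16, are the other risks. A change to CpCo(CO)2 under irradiation or to Cp*RuCl(cod) would alter only the conditions.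

The fallback uses known chemistry, sets out from 7 and comes back at 19. Sulfonylation of 7 (TsCl, Et3N, CH2Cl2) should give 9-iodo-5-methoxy-2,2-dimethyl-8-oxo-3,4-dihydro-2H,8H-pyrano[2,3-f]chromen-10-yl 4-methylbenzenesulfonate F1. Addition–elimination with 3-(methoxymethoxy)phenol and K2CO3 in MeCN should give 9-iodo-5-methoxy-10-[3-(methoxymethoxy)phenoxy]-2,2-dimethyl-3,4-dihydro-2H,8H-pyrano[2,3-f]chromen-8-one F2. Intramolecular direct arylation (Pd(OAc)2, PCy3·HBF4, K2CO3, DMA, 110 °C) should close ring C para to the acetal oxygen: zerovalent palladium inserts into C–I, the aryl C–H is palladated, and reductive elimination follows. This gives the 9-O-methoxymethyl ether of the target F3, and HCl in MeOH/THF then gives 19.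

**Step 7.** Deprotonation places the vinyl anion anti to the C–O bond, so expulsion of the coumarin oxyanion (a carboxylate-like leaving group) with release of 9 can compete with the syn loss of chloride. Attack of the organolithium at the lactone or at the oxygen-bearing ring carbon, and hydration of the terminal ynol ether during work-up, are further risks.

The fallback sets out from 7 and comes back at 15. The vinylation of step 5 is run with tribromoethylene in place of 8, which should give 10-{[(E)-1,2-dibromoethenyl]oxy}-9-iodo-5-methoxy-2,2-dimethyl-3,4-dihydro-2H,8H-pyrano[2,3-f]chromen-8-one F4. Sonogashira coupling with 11 at room temperature (C–I before C–Br) should give the 9-[(trimethylsilyl)ethynyl] analogue F5. Activated Zn dust in THF should then remove the two trans bromines by reductive anti-elimination and give 15 under neutral conditions. No organolithium is used, and no carbanion sits anti to the oxyanion leaving group.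

**Step 5.** The stabilised, ambident coumarin oxyanion may add too slowly to the transient dihaloalkyne, or may react through the lactone oxygen or through carbon with loss of iodine.

The fallback attaches the two-carbon unit by O-alkylation and makes the triple bond afterwards; it sets out from 7 and comes back at 15. Mitsunobu reaction (PPh3, diisopropyl azodicarboxylate, 2,2-dimethoxyethanol, THF) should give 10-(2,2-dimethoxyethoxy)-9-iodo-5-methoxy-2,2-dimethyl-3,4-dihydro-2H,8H-pyrano[2,3-f]chromen-8-one F6. Sonogashira coupling with 11 should give the 9-[(trimethylsilyl)ethynyl] acetal F7. Aqueous formic acid should unmask the aldehyde, {[5-methoxy-2,2-dimethyl-8-oxo-9-[(trimethylsilyl)ethynyl]-3,4-dihydro-2H,8H-pyrano[2,3-f]chromen-10-yl]oxy}acetaldehyde F8. KN(SiMe3)2 and PhNTf2 in THF at −78 °C should give the (Z)-enol triflate F9, which is not isolated. A further equivalent of KN(SiMe3)2 should eliminate triflate anti to the vinylic hydrogen next to oxygen and give 15.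

**Step 10.** Ipso-protonation at C7 may be sluggish, because C7 is meta to both oxygen donors of ring D. Forcing the acid could open ring E or lead to substitution at the electron-rich C4.

The fallback changes the mechanism to nucleophilic cleavage at silicon; it sets out from 18 and comes back at 19. KOSiMe3 (4 equiv) in wet DMSO at 60 °C should open the lactone reversibly and cleave the Ar–Si bond. This gives, as its potassium salt, 6-hydroxy-2-(7-hydroxy-5-methoxy-2,2-dimethylchroman-8-yl)-1-benzofuran-3-carboxylic acid F10. Acidification with aqueous HCl, with warm AcOH if needed, should close the lactone again to 19.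

**Step 2.** Over-alkylation of the still activated arene and low conversion are likely, since part of the acylphloroglucinol is tied up as a BF3 chelate.

The fallback builds ring E by a pericyclic route; it sets out from 2 and comes back at 5. Mono-O-alkylation with 3-chloro-3-methylbut-1-yne (K2CO3, KI, CuI cat., acetone) should give 1-{2-hydroxy-4-methoxy-6-[(2-methylbut-3-yn-2-yl)oxy]phenyl}ethan-1-one F11. Heating in N,N-diethylaniline at 150 °C should give 1-(7-hydroxy-5-methoxy-2,2-dimethyl-2H-chromen-8-yl)ethan-1-one F12, by propargyl Claisen rearrangement to the only free ortho carbon, 1,5-hydrogen shift and oxa-6π closure. Hydrogenation (H2, Pd/C, EtOAc) then gives 5.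

Further compounds
F1 | step 8 | 9-iodo-5-methoxy-2,2-dimethyl-8-oxo-3,4-dihydro-2H,8H-pyrano[2,3-f]chromen-10-yl 4-methylbenzenesulfonate | COc1cc2oc(=O)c(I)c(OS(=O)(=O)c3ccc(C)cc3)c2c2c1CCC(C)(C)O2
F2 | step 8 | 9-iodo-5-methoxy-10-[3-(methoxymethoxy)phenoxy]-2,2-dimethyl-3,4-dihydro-2H,8H-pyrano[2,3-f]chromen-8-one | COc1cc2oc(=O)c(I)c(Oc3cccc(OCOC)c3)c2c2c1CCC(C)(C)O2
F3 | step 8 | 9-O-methoxymethyl ether of the target | COc1cc2oc(=O)c3c4ccc(OCOC)cc4oc3c2c2c1CCC(C)(C)O2
F4 | step 7 | 10-{[(E)-1,2-dibromoethenyl]oxy}-9-iodo-5-methoxy-2,2-dimethyl-3,4-dihydro-2H,8H-pyrano[2,3-f]chromen-8-one | COc1cc2oc(=O)c(I)c(O/C(Br)=C\Br)c2c2c1CCC(C)(C)O2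
F5 | step 7 | 10-{[(E)-1,2-dibromoethenyl]oxy}-5-methoxy-2,2-dimethyl-9-[(trimethylsilyl)ethynyl]-3,4-dihydro-2H,8H-pyrano[2,3-f]chromen-8-one | COc1cc2oc(=O)c(C#C[Si](C)(C)C)c(O/C(Br)=C\Br)c2c2c1CCC(C)(C)O2
F6 | step 5 | 10-(2,2-dimethoxyethoxy)-9-iodo-5-methoxy-2,2-dimethyl-3,4-dihydro-2H,8H-pyrano[2,3-f]chromen-8-one | COc1cc2oc(=O)c(I)c(OCC(OC)OC)c2c2c1CCC(C)(C)O2
F7 | step 5 | 10-(2,2-dimethoxyethoxy)-5-methoxy-2,2-dimethyl-9-[(trimethylsilyl)ethynyl]-3,4-dihydro-2H,8H-pyrano[2,3-f]chromen-8-one | COc1cc2oc(=O)c(C#C[Si](C)(C)C)c(OCC(OC)OC)c2c2c1CCC(C)(C)O2
F8 | step 5 | {[5-methoxy-2,2-dimethyl-8-oxo-9-[(trimethylsilyl)ethynyl]-3,4-dihydro-2H,8H-pyrano[2,3-f]chromen-10-yl]oxy}acetaldehyde | COc1cc2oc(=O)c(C#C[Si](C)(C)C)c(OCC=O)c2c2c1CCC(C)(C)O2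
F9 | step 5 | (Z)-enol triflate of F8 | COc1cc2oc(=O)c(C#C[Si](C)(C)C)c(O/C=C\OS(=O)(=O)C(F)(F)F)c2c2c1CCC(C)(C)O2
F10 | step 10 | 6-hydroxy-2-(7-hydroxy-5-methoxy-2,2-dimethylchroman-8-yl)-1-benzofuran-3-carboxylic acid | COc1cc(O)c(-c2oc3cc(O)ccc3c2C(=O)O)c2c1CCC(C)(C)O2
F11 | step 2 | 1-{2-hydroxy-4-methoxy-6-[(2-methylbut-3-yn-2-yl)oxy]phenyl}ethan-1-one | CC(=O)c1c(O)cc(OC)cc1OC(C)(C)C#C
F12 | step 2 | 1-(7-hydroxy-5-methoxy-2,2-dimethyl-2H-chromen-8-yl)ethan-1-one | CC(=O)c1c(O)cc(OC)c2c1OC(C)(C)C=C2
A1 | alternative 1 | 7-(benzyloxy)-3-(2-diazoacetyl)-1H-[1]benzofuro[3,2-c]pyran-1-one | [N-]=[N+]=CC(=O)c1cc2oc3cc(OCc4ccccc4)ccc3c2c(=O)o1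
A2 | alternative 1 | 7-(benzyloxy)-3-(2-oxoethenyl)-1H-[1]benzofuro[3,2-c]pyran-1-one (vinylketene) | O=C=Cc1cc2oc3cc(OCc4ccccc4)ccc3c2c(=O)o1
A3 | alternative 1 | 1-methoxy-5-methylhex-4-en-1-yne | COC#CCC=C(C)C
A4 | alternative 1 | 9-benzyloxy-1-hydroxy-3-methoxy-2-prenylcoumestan | COc1cc2oc(=O)c3c4ccc(OCc5ccccc5)cc4oc3c2c(O)c1CC=C(C)C
A5 | alternative 2 | 5-methoxy-2,2-dimethyl-8-(trimethylsilyl)chroman-7-yl trifluoromethanesulfonate | COc1cc(OS(=O)(=O)C(F)(F)F)c([Si](C)(C)C)c2c1CCC(C)(C)O2
A6 | alternative 2 | 5-methoxy-2,2-dimethyl-7,8-didehydrochroman (aryne) | COC1=CC#CC2=C1CCC(C)(C)O2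
A7 | alternative 2 | 6-(benzyloxy)-2-bromobenzofuran-3-carboxylic acid | OC(=O)c1c(Br)oc2cc(OCc3ccccc3)ccc12
A8 | alternative 2 | 9-O-benzyl ether of the target | COc1cc2oc(=O)c3c4ccc(OCc5ccccc5)cc4oc3c2c2c1CCC(C)(C)O2
A9 | alternative 3 | 9-benzyloxy-3-methoxy-1-[(2-methylbut-3-yn-2-yl)oxy]coumestan | COc1cc2oc(=O)c3c4ccc(OCc5ccccc5)cc4oc3c2c(OC(C)(C)C#C)c1
A10 | alternative 3 | 9-O-benzyl ether of the ring E dehydro (chromene) target | COc1cc2oc(=O)c3c4ccc(OCc5ccccc5)cc4oc3c2c2c1C=CC(C)(C)O2
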